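Count the substrate.

| setting | ash | Saturday's | Sunday's |
|---|---|---|---|
| substrate | 0.22 M | 0.15 M | 0.15 M |
| coupling partner | 0.375 M | 0.375 M | 0.225 M |
| remark | run made earlier |  |  |
| time |  | 12 h | 12 h |

ash run (percent of the substrate charged)

| time / h | double product / % | first product / % | substrate / % |
|---|---|---|---|
| 1.00 | 0.2 | 6.8 | 87.5 |
| 2.00 | 0.4 | 12.1 | 77.1 |
| 3.00 | 0.7 | 17.4 | 68.1 |
| 4.00 | 1.2 | 21.5 | 61.8 |

(each reading ± 0.3 percentage points)

- first product is meant together with its crystals
- released group is meant together with its idle adduct
- solid, in amounts per volume of the solution: crystals
- candidate steps: substrate + released group <-> idle adduct; crystals <-> first product; coupling partner + first product -> double product + released group; substrate + coupling partner -> first product + released group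

- which of these holds the largest part of the substrate at the end of Saturday's (substrate / first product / double product)
- which of these holds the largest part of the substrate at the end of Sunday's (substrate / first product / double product)
- double product at the end of Sunday's, in percent of the substrate charged

My ledger opens on the last line of the ash run. Of the charge, 61.8 % is free substrate, 22.7 % has coupled to first or double product, and I book the missing 15.5 % as idle adduct. I carry one number, the selectivity factor s, defined as 2 times the double product over the square of the coupled share. Its zero of scale is the even case: if first product took its second coupling as readily as substrate takes its first, s would be 1 at low conversion. The ash run reads s = 0.466, from a double product carrying a scatter of 0.3 percentage points.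

I assume that free substrate falls by the same factor at equal c(coupling partner)·t, and that the ash split between coupled share and adduct holds. Sunday's has 1.80 times the ash value of c(coupling partner)·t, taken at the charge. That leaves 42.1 % free substrate and 34.4 % coupled. The books close on 23.5 % adduct, 2.76 % double product and 31.6 % first product. The same steps for Saturday's give 23.6 % free substrate and 45.4 % coupled, so first product leads there.

The forecast names first product for Saturday's and substrate for Sunday's, with 3.2 % double product on Sunday's, a figure above my 2.76 %. Its ground is that “most released group is bound and substrate is sequestered”.

The flask gives first product on Saturday's, 41.8 % against 31.8 % substrate. On Sunday's it gives substrate, 47.7 % against 30.8 % first product, with 2.30 % double product.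

    substrate + released group ⇌ idle adduct, settled at all times (K = 16.8 L mol⁻¹)
    crystals ⇌ first product, rate k2*(cs2 - [first product]) while solid is left; crystals form when [first product] > cs2 (solubility = 2.30 mM, k = 11.5 h⁻¹)
    coupling partner + first product → double product + released group (k = 0.573 L mol⁻¹ h⁻¹)
    substrate + coupling partner → first product + released group (k = 0.204 L mol⁻¹ h⁻¹)

Sunday's gives s = 0.421, below the even case, although the coupling of first product has the larger constant. Sunday's double product stays this low because of the limit of solubility of first product together with the time allowed, each being a part of the reason. Without the limit Sunday's gives 15.1 % at the asked time; with the limit in place and the time taken to 120 h, Sunday's gives 13.4 %. With 0.037 M substrate, the neighbour of Sunday's has a coupled share for which the carried s gives 3.34 %, but that flask holds 8.86 %.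

(The numbers in the tables are simulated with made-up constants; scatter was added.)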